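**Retrosynthetic overview**

1. Locants: ring A = cyclobutane, ring B = cyclohexene fused to it, ring C = ring carrying CO2H and both OH, ring D = cyclopentane; ring-C atoms are a (tertiary C–OH), b (C–CO2H), c (=CH), d (CHOH), e (CH at the C/D junction), f (central CH shared by B, C and D).
2. Target 24 ⇐ ring-C 1,3-diene acid 22 (a=b, c=d) by singlet-oxygen (4+2) addition and O–O reduction, which delivers both OH groups cis; 22 ⇐ cycloadduct 21 by β-elimination of the silyloxy group at a.
3. Key disconnection: ring C ⇐ a cyclobut-2-ene-1-carboxylate built from b, c, d, e (σ bond b–e) plus the a=f silyl enol ether bond of a ring-B 2-silyloxy-1,3-diene. Thermal 4π opening and intramolecular (4+2) capture enlarge the four-membered ring by the atoms a and f. The enabling feature is that b–c–d–e is a but-2-ene-1,4-diyl unit flanked by oxygen-bearing a and by f, and that e hangs on ring A through one CH2, so the same event closes ring D.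
4. Precursor 18 ⇐ enone bromide 12 + chloro acid 15 (from photo-isomerised 2-pyranone) by zinc/palladium allyl–alkyl coupling; 12 ⇐ cyclobutanone 7 by methylenation, hydroboration, bromination and allylic oxidation.
5. Rings A/B ⇐ auxiliary-controlled keteniminium (2+2) cycloaddition of decanamide 3 with cyclohexa-1,3-diene; ring order: A onto preformed B, temporary cyclobutene, then D and C together.

Key step: step 11

Remark: the (2R,5R) auxiliary is assumed to induce the absolute configuration drawn for 7; if the opposite sense is found, the commercial (2S,5S) enantiomer of 2 is used with no other change.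
Remark: 15 is racemic, so 17 and 18 are pairs of trans epimers at the two cyclobutene sp3 carbons (one epimer drawn); both centres are erased in step 11.

**Step 1**
Reactants: 1 decanoyl chloride; 2 (2R,5R)-2,5-dimethylpyrrolidine
Product: 3 1-[(2R,5R)-2,5-dimethylpyrrolidin-1-yl]decan-1-one
Conditions: Et3N, CH2Cl2, 0 °C → rt
Reagents that add atoms: none
Why: N-acylation of the C2-symmetric secondary amine by the acid chloride should be clean and installs the chiral auxiliary without creating a stereocentre.

**Step 2**
Reactants: 3 1-[(2R,5R)-2,5-dimethylpyrrolidin-1-yl]decan-1-one; 4 cyclohexa-1,3-diene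
Product: 7 cis-fused 8-exo-octylbicyclo[4.2.0]oct-2-en-7-one, via keteniminium triflate 5 (not isolated), via cyclobutaniminium triflate 6 (not isolated)
Conditions: Tf2O, 2,4,6-collidine (2.2 equiv), ClCH2CH2Cl, −20 → 60 °C; H2O, rt; DBU (cat.), CH2Cl2, rt
Reagents that add atoms: water, O
Why: In this keteniminium (2+2) cycloaddition the electrophilic central carbon should attack a diene terminus and close on the neighbouring carbon, giving only the 7-one/8-alkyl regioisomer with cis ring fusion, while the C2-symmetric pyrrolidine differentiates the faces of the keteniminium C=C bond (absolute configuration of both ring-fusion carbons) and, after hydrolysis, DBU equilibrates the enolisable octyl-bearing carbon to the exo epimer on the convex face.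

**Step 3**
Reactants: 7 cis-fused 8-exo-octylbicyclo[4.2.0]oct-2-en-7-one
Product: 8 cis-fused 7-methylidene-8-exo-octylbicyclo[4.2.0]oct-2-ene
Conditions: Ph3PCH3Br, KOtBu, THF, 0 °C → rt
Reagents that add atoms: methyltriphenylphosphonium bromide, C[P+](c1ccccc1)(c1ccccc1)c1ccccc1.[Br-]
Why: Wittig methylenation of the strained, electrophilic cyclobutanone should be fast, and any base-induced epimerisation next to the carbonyl before olefination returns the same thermodynamic exo-octyl epimer.

**Step 4**
Reactants: 8 cis-fused 7-methylidene-8-exo-octylbicyclo[4.2.0]oct-2-ene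
Product: 10 (8-exo-octylbicyclo[4.2.0]oct-2-en-7-endo-yl)methanol, via B-alkyl-9-BBN adduct 9 (not isolated)
Conditions: 9-BBN, THF, 0 °C → rt; NaOH, H2O2, H2O, 0 °C
Reagents that add atoms: hydrogen peroxide, OO
Why: In this hydroboration–oxidation 9-BBN should add to the 1,1-disubstituted exocyclic alkene far faster than to the cis-disubstituted ring alkene, boron going to the terminal carbon and hydrogen to the ring carbon from the convex exo face (the concave face is screened by the six-membered ring), so the new CH2 group is endo and trans to the octyl group.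

**Step 5**
Reactants: 10 (8-exo-octylbicyclo[4.2.0]oct-2-en-7-endo-yl)methanol
Product: 11 7-endo-(bromomethyl)-8-exo-octylbicyclo[4.2.0]oct-2-ene
Conditions: CBr4, PPh3, CH2Cl2, 0 °C
Reagents that add atoms: carbon tetrabromide, BrC(Br)(Br)Br
Why: The Appel reaction converts the primary alcohol into the bromide under neutral conditions that leave the ring alkene and the cyclobutane stereocentres untouched.

**Step 6**
Reactants: 11 7-endo-(bromomethyl)-8-exo-octylbicyclo[4.2.0]oct-2-ene
Product: 12 8-endo-(bromomethyl)-7-exo-octylbicyclo[4.2.0]oct-4-en-3-one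
Conditions: Rh2(cap)4 (1 mol %; dirhodium tetrakis(caprolactamate)), t-BuOOH (70% aq.), CH2Cl2, rt
Reagents that add atoms: tert-butyl hydroperoxide, CC(C)(C)OO
Why: In this radical allylic oxidation hydrogen abstraction should occur at the only allylic methylene and peroxidation at the less hindered allyl terminus remote from the ring fusion, giving the enone after loss of tert-butanol, because the allylic cyclobutane methine C–H is stronger and hindered and the primary bromide is inert.

**Step 7**
Reactants: 13 2H-pyran-2-one
Product: 14 2-oxabicyclo[2.2.0]hex-5-en-3-one (racemic)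
Conditions: hν (300 nm), Et2O, −10 °C, flow reactor
Reagents that add atoms: none
Why: Photochemical 4π electrocyclisation of 2-pyranone should give the cis-fused bicyclic β-lactone, a latent cyclobutenyl allyl electrophile that is kept in solution.

**Step 8**
Reactants: 14 2-oxabicyclo[2.2.0]hex-5-en-3-one
Product: 15 cis-4-chlorocyclobut-2-ene-1-carboxylic acid (racemic)
Conditions: HCl (2 M in Et2O), 0 °C
Reagents that add atoms: hydrogen chloride, Cl
Why: Chloride opening of the strained allylic β-lactone should give the bench-stable cis chloro acid, the cis relationship following from the cis-fused lactone.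

**Step 9**
Reactants: 12 8-endo-(bromomethyl)-7-exo-octylbicyclo[4.2.0]oct-4-en-3-one; 15 cis-4-chlorocyclobut-2-ene-1-carboxylic acid
Product: 17 trans-4-[(7-exo-octyl-3-oxobicyclo[4.2.0]oct-4-en-8-endo-yl)methyl]cyclobut-2-ene-1-carboxylic acid, via alkylzinc bromide 16 (not isolated)
Conditions: 12, Zn dust, LiCl, THF, 45 °C; then 15 + LiN(SiMe3)2 (THF, −78 °C), Pd2(dba)3 (2.5 mol %), P(2-furyl)3 (10 mol %), 0 °C → rt; aq. HCl work-up
Reagents that add atoms: none
Why: LiCl-assisted zinc insertion should give a primary alkylzinc that tolerates the enone, and palladium-catalysed allyl–alkyl coupling (oxidative addition with inversion, alkyl transfer from zinc to palladium, reductive elimination with retention) places the alkyl group trans to the carboxylate, attack at either allyl terminus giving the same constitution.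

**Step 10**
Reactants: 17 trans-4-[(7-exo-octyl-3-oxobicyclo[4.2.0]oct-4-en-8-endo-yl)methyl]cyclobut-2-ene-1-carboxylic acid
Product: 18 tert-butyldimethylsilyl trans-4-{[3-(tert-butyldimethylsilyloxy)-7-exo-octylbicyclo[4.2.0]octa-2,4-dien-8-endo-yl]methyl}cyclobut-2-ene-1-carboxylate
Conditions: LiN(iPr)2 (2.2 equiv), THF, −78 °C; TBSOTf (2.3 equiv), −78 → 0 °C
Reagents that add atoms: tert-butyldimethylsilyl trifluoromethanesulfonate, CC(C)(C)[Si](C)(C)OS(=O)(=O)C(F)(F)F
Why: Kinetic deprotonation of the carboxylate-protected enone at the α′-methylene (not at the γ-methine on the cyclobutane) and O-silylation should give the cross-conjugated 2-silyloxy-1,3-diene, the carboxylate becoming the silyl ester that masks the acid during the thermal step.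

**Step 11**
Reactants: 18 tert-butyldimethylsilyl trans-4-{[3-(tert-butyldimethylsilyloxy)-7-exo-octylbicyclo[4.2.0]octa-2,4-dien-8-endo-yl]methyl}cyclobut-2-ene-1-carboxylate
Product: 21 tetracyclic cycloadduct acid (silyl ether at a; sp3 CH–CO2H at b, carboxyl cis to the silyloxy group; c=d alkene), via ring-opened silyl dienoate 19 (not isolated), via silyl ester cycloadduct 20 (not isolated)
Conditions: PhMe (0.01 M), BHT (cat.), 110 °C, sealed tube, argon; then MeOH, rt
Reagents that add atoms: none
Why: At 110 °C the trans-3,4-disubstituted cyclobutene of 18 should open by thermal conrotatory 4π electrocyclic ring opening, both substituents turning outward, to the (2E,4E)-dienoate 19, and this electron-poor diene is captured at once by the electron-rich a=f silyl enol ether bond of ring B in an intramolecular inverse-electron-demand Diels–Alder reaction, so that the former four-membered ring (b, c, d, e) is enlarged by the two atoms a and f to ring C. The closest known reaction types are the 4π opening of trans-4-alkylcyclobut-2-enecarboxylates to (2E,4E)-dienoates and the thermal intramolecular Diels–Alder reaction of a bicyclo[4.2.0]octa-2,4-diene with a CH2-linked diene on its cyclobutane; the tandem is the aliphatic counterpart of the benzocyclobutene opening/cycloaddition annulation. Ring C closes by the concerted suprafacial (4+2) union b–a and e–f, and ring D closes in the same event as the five-membered ring defined by the tether CH2–CH(ring A)–CH(ring A) between e and f. C-a and C-f are set by suprafacial addition to the cis ring-B bond from the face that carries the endo CH2 tether (silyloxy group at a and hydrogen at f stay cis, on the convex face), C-e by the E geometry of the distal diene bond in the only transition state the short tether allows (hydrogen at e trans to hydrogen at f), and C-b by the E geometry of the proximal bond (carboxyl cis to the ring-D methylene). The step needs the dienoate to act as the 4π partner toward the a=f bond instead of becoming a dienophile for the silyloxydiene, and it must outrun hydrogen shifts in the cyclooctatriene valence isomer of 18; the three-atom tether holds the diene under the a=f bond and not across ring B, the polarity is matched (nucleophilic C-f to the δ carbon, C-a to the α carbon), and high dilution suppresses intermolecular cycloaddition, while the unproductive cis-fused valence isomer returns through the cyclooctatriene. Methanol then cleaves only the silyl ester.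

**Step 12**
Reactants: 21 tetracyclic cycloadduct acid
Product: 22 tetracyclic trienoic acid (ring C = a=b, c=d diene with CO2H at b; ring-B alkene kept)
Conditions: LiN(iPr)2 (2.5 equiv), THF, −78 → 0 °C; AcOH quench
Reagents that add atoms: none
Why: E1cB elimination from the carboxylic acid dianion should expel the β-silyloxy group, whose axial C–O bond is aligned with the enediolate π system, to give the ring-C cyclohexa-1,3-diene acid, deliberately erasing the centres at a and b while the ring-fusion centres stay untouched at this temperature and stoichiometry.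

**Step 13**
Reactants: 22 tetracyclic trienoic acid
Product: 24 target acid CNP0106718.3, via endoperoxide 23 (not isolated)
Conditions: O2, tetraphenylporphyrin (cat.), hν (white LED), CH2Cl2, −30 °C; then thiourea, MeOH, rt
Reagents that add atoms: dioxygen, O=O
Why: Singlet-oxygen (4+2) cycloaddition should occur at the only s-cis diene (ring C; the diene spanning rings B and C is locked s-trans) and thiourea reduction of the O–O bond then gives the cis-1,4-diol, both C–O stereocentres being set in the cycloaddition by oxygen adding to the convex face that carries the hydrogen at f, anti to the folded cyclobutane/cyclopentane face.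

**Compound list**

1 | decanoyl chloride | CCCCCCCCCC(=O)Cl | starting material
2 | (2R,5R)-2,5-dimethylpyrrolidine | C[C@@H]1CC[C@@H](C)N1 | starting material
3 | 1-[(2R,5R)-2,5-dimethylpyrrolidin-1-yl]decan-1-one | CCCCCCCCCC(=O)N1[C@H](C)CC[C@H]1C | intermediate
4 | cyclohexa-1,3-diene | C1=CC=CCC1 | starting material
5 | (2R,5R)-1-(dec-1-en-1-ylidene)-2,5-dimethylpyrrolidin-1-ium triflate (keteniminium salt, not isolated) | CCCCCCCCC=C=[N+]1[C@H](C)CC[C@H]1C.[O-]S(=O)(=O)C(F)(F)F | intermediate
6 | (2R,5R)-1-(cis-fused 8-exo-octylbicyclo[4.2.0]oct-2-en-7-ylidene)-2,5-dimethylpyrrolidin-1-ium triflate (not isolated) | CCCCCCCC[C@H]1[C@@H]2C=CCC[C@@H]2C1=[N+]3[C@H](C)CC[C@H]3C.[O-]S(=O)(=O)C(F)(F)F | intermediate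
7 | cis-fused 8-exo-octylbicyclo[4.2.0]oct-2-en-7-one | CCCCCCCC[C@H]1[C@@H]2C=CCC[C@@H]2C1=O | intermediate
8 | cis-fused 7-methylidene-8-exo-octylbicyclo[4.2.0]oct-2-ene | CCCCCCCC[C@H]1[C@@H]2C=CCC[C@@H]2C1=C | intermediate
9 | 9-[(8-exo-octylbicyclo[4.2.0]oct-2-en-7-endo-yl)methyl]-9-borabicyclo[3.3.1]nonane (not isolated) | CCCCCCCC[C@H]1[C@@H]2C=CCC[C@@H]2[C@@H]1CB3C4CCCC3CCC4 | intermediate
10 | (8-exo-octylbicyclo[4.2.0]oct-2-en-7-endo-yl)methanol | CCCCCCCC[C@H]1[C@@H]2C=CCC[C@@H]2[C@@H]1CO | intermediate
11 | 7-endo-(bromomethyl)-8-exo-octylbicyclo[4.2.0]oct-2-ene | CCCCCCCC[C@H]1[C@@H]2C=CCC[C@@H]2[C@@H]1CBr | intermediate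
12 | 8-endo-(bromomethyl)-7-exo-octylbicyclo[4.2.0]oct-4-en-3-one | CCCCCCCC[C@H]1[C@@H]2C=CC(=O)C[C@@H]2[C@@H]1CBr | intermediate
13 | 2H-pyran-2-one | O=C1C=CC=CO1 | starting material
14 | 2-oxabicyclo[2.2.0]hex-5-en-3-one (racemic, one enantiomer drawn) | O=C1O[C@H]2C=C[C@@H]12 | intermediate
15 | cis-4-chlorocyclobut-2-ene-1-carboxylic acid (racemic, one enantiomer drawn) | OC(=O)[C@H]1C=C[C@H]1Cl | intermediate
16 | [(7-exo-octyl-3-oxobicyclo[4.2.0]oct-4-en-8-endo-yl)methyl]zinc bromide (not isolated) | CCCCCCCC[C@H]1[C@@H]2C=CC(=O)C[C@@H]2[C@@H]1C[Zn]Br | intermediate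
17 | trans-4-[(7-exo-octyl-3-oxobicyclo[4.2.0]oct-4-en-8-endo-yl)methyl]cyclobut-2-ene-1-carboxylic acid (one of two trans epimers drawn) | CCCCCCCC[C@H]1[C@@H]2C=CC(=O)C[C@@H]2[C@@H]1C[C@H]3C=C[C@@H]3C(=O)O | intermediate
18 | tert-butyldimethylsilyl trans-4-{[3-(tert-butyldimethylsilyloxy)-7-exo-octylbicyclo[4.2.0]octa-2,4-dien-8-endo-yl]methyl}cyclobut-2-ene-1-carboxylate (one of two trans epimers drawn) | CCCCCCCC[C@H]1[C@@H]2C=CC(O[Si](C)(C)C(C)(C)C)=C[C@@H]2[C@@H]1C[C@H]3C=C[C@@H]3C(=O)O[Si](C)(C)C(C)(C)C | intermediate
19 | tert-butyldimethylsilyl (2E,4E)-6-[3-(tert-butyldimethylsilyloxy)-7-exo-octylbicyclo[4.2.0]octa-2,4-dien-8-endo-yl]hexa-2,4-dienoate (not isolated) | CCCCCCCC[C@H]1[C@@H]2C=CC(O[Si](C)(C)C(C)(C)C)=C[C@@H]2[C@@H]1C/C=C/C=C/C(=O)O[Si](C)(C)C(C)(C)C | intermediate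
20 | tetracyclic cycloadduct, silyl ether at a and silyl ester at b (not isolated) | CCCCCCCC[C@H]1[C@@H]2C=C[C@]3(O[Si](C)(C)C(C)(C)C)[C@@H](C(=O)O[Si](C)(C)C(C)(C)C)C=C[C@H]4C[C@H]1[C@H]2[C@@H]43 | intermediate
21 | tetracyclic cycloadduct acid: silyl ether at a, CH–CO2H at b (carboxyl cis to the silyloxy group), c=d alkene | CCCCCCCC[C@H]1[C@@H]2C=C[C@]3(O[Si](C)(C)C(C)(C)C)[C@@H](C(=O)O)C=C[C@H]4C[C@H]1[C@H]2[C@@H]43 | intermediate
22 | tetracyclic trienoic acid: ring C as the a=b, c=d diene with CO2H at b | CCCCCCCC[C@H]1[C@@H]2C=CC3=C(C(=O)O)C=C[C@H]4C[C@H]1[C@H]2[C@@H]43 | intermediate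
23 | endoperoxide: O–O bridge from a to d on the face of the hydrogen at f (not isolated) | CCCCCCCC[C@H]1[C@@H]2C=C[C@]3(OO5)C(C(=O)O)=C[C@@H]5[C@H]4C[C@H]1[C@H]2[C@@H]43 | intermediate
24 | CNP0106718.3: tetracyclic acid with cis-1,4-diol (OH at a and d) and b=c alkene bearing CO2H | CCCCCCCC[C@H]1[C@@H]2C=C[C@]3(O)C(C(=O)O)=C[C@@H](O)[C@H]4C[C@H]1[C@H]2[C@@H]43 | target

**Step count and risks**

Total: 13 steps. Longest linear sequence: 11 steps (1–6, 9–13); steps 7–8 are a two-step branch.

Most likely to fail:

Step 11. Before the cyclobutene has opened, the silyloxydiene may engage the dienoate as the 4π partner (bicyclo[2.2.2]octene mode), isomerise by hydrogen shift in its cyclooctatriene valence isomer, or lose its silyl group. The fallback sets out from 17 and keeps the ring enlargement but uses the unactivated ring-B diene. The kinetic enolate of 17 (LiN(iPr)2, 2.2 equiv) is trapped with PhNTf2 to give the dienyl triflate acid F1. Reduction with Pd(OAc)2/PPh3, Bu3N and HCO2H in DMF at 40 °C should give the parent bicyclo[4.2.0]octa-2,4-diene acid F2. Heating F2 in toluene at 110 °C brings about the same cyclobutene opening and intramolecular Diels–Alder enlargement, now with the plain ring-B alkene, to give the cycloadduct acid F3 (hydrogen at a). Its dianion is selenenylated with PhSeBr on the convex face to the α-phenylselenyl acid F4, and H2O2 oxidation with syn-elimination toward the hydrogen at a comes back to the route at 22.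

Step 13. Singlet oxygen may add to the concave face of the ring-C diene and give the bis-epimeric diol. The fallback sets out from 22 and delivers both oxygens to the face opposite the one a reagent approaches. Esterification with Me3SiCHN2 gives the methyl ester F5. Palladium-catalysed cis-1,4-diacetoxylation (Pd(OAc)2 cat., LiOAc, LiCl cat., p-benzoquinone, AcOH, rt) should give the cis-diacetate F6, because the metal binds the accessible face and both acetates enter by external attack anti to it. LiOH in THF/H2O cleaves both acetates and the methyl ester and comes back at 24.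

Step 9. Zinc insertion next to the enone may be sluggish, the zinc reagent may be protonated by the acid partner, or homocoupling may dominate. The fallback sets out from 12 and masks the carbonyl before the C–C coupling. LiN(iPr)2 and TBSOTf convert 12 into the bromo silyl dienol ether F7, and Zn/LiCl then gives the alkylzinc bromide F8. Coupling under Pd2(dba)3/P(2-furyl)3 with the silyl ester F9, made from 15 with TBSCl and imidazole, should give 18 directly, so the route is rejoined at 18 with the same number of steps.

**Further compounds**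

F1 | step 11 | trans-4-{[7-exo-octyl-3-(trifluoromethanesulfonyloxy)bicyclo[4.2.0]octa-2,4-dien-8-endo-yl]methyl}cyclobut-2-ene-1-carboxylic acid | CCCCCCCC[C@H]1[C@@H]2C=CC(OS(=O)(=O)C(F)(F)F)=C[C@@H]2[C@@H]1C[C@H]3C=C[C@@H]3C(=O)O
F2 | step 11 | trans-4-[(7-exo-octylbicyclo[4.2.0]octa-2,4-dien-8-endo-yl)methyl]cyclobut-2-ene-1-carboxylic acid | CCCCCCCC[C@H]1[C@@H]2C=CC=C[C@@H]2[C@@H]1C[C@H]3C=C[C@@H]3C(=O)O
F3 | step 11 | tetracyclic cycloadduct acid with hydrogen at a (cis to hydrogen at f), CH–CO2H at b, c=d alkene | CCCCCCCC[C@H]1[C@@H]2C=C[C@@H]3[C@@H](C(=O)O)C=C[C@H]4C[C@H]1[C@H]2[C@@H]43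
F4 | step 11 | α-phenylselenyl derivative of F3 (SePh at b, cis to hydrogen at a) | CCCCCCCC[C@H]1[C@@H]2C=C[C@@H]3[C@]([Se]c5ccccc5)(C(=O)O)C=C[C@H]4C[C@H]1[C@H]2[C@@H]43
F5 | step 13 | methyl ester of 22 | CCCCCCCC[C@H]1[C@@H]2C=CC3=C(C(=O)OC)C=C[C@H]4C[C@H]1[C@H]2[C@@H]43
F6 | step 13 | methyl ester of 24 with acetates at a and d (cis-1,4-diacetate) | CCCCCCCC[C@H]1[C@@H]2C=C[C@]3(OC(C)=O)C(C(=O)OC)=C[C@@H](OC(C)=O)[C@H]4C[C@H]1[C@H]2[C@@H]43
F7 | step 9 | 8-endo-(bromomethyl)-3-(tert-butyldimethylsilyloxy)-7-exo-octylbicyclo[4.2.0]octa-2,4-diene | CCCCCCCC[C@H]1[C@@H]2C=CC(O[Si](C)(C)C(C)(C)C)=C[C@@H]2[C@@H]1CBr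
F8 | step 9 | {[3-(tert-butyldimethylsilyloxy)-7-exo-octylbicyclo[4.2.0]octa-2,4-dien-8-endo-yl]methyl}zinc bromide | CCCCCCCC[C@H]1[C@@H]2C=CC(O[Si](C)(C)C(C)(C)C)=C[C@@H]2[C@@H]1C[Zn]Br
F9 | step 9 | tert-butyldimethylsilyl cis-4-chlorocyclobut-2-ene-1-carboxylate (racemic) | CC(C)(C)[Si](C)(C)OC(=O)[C@H]1C=C[C@H]1Cl
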